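**Assumption:** Labdane numbering is used (C-17 = methyl on C-8, C-18/C-19 = gem-dimethyl on C-4, C-20 = methyl on C-10, C-15 = lactone C=O, C-16 = lactone OCH2). The target is read as (5S,7R,8R,9R,10S,13R)-9α,13-epoxy-7β-hydroxy-6-oxolabdan-15,16-olide, and the two C-13 epimers formed in the last step are taken to be separable by chromatography.

## Retrosynthetic overview

1. The spiro-tetrahydrofuran (C9–O–C13) is closed last, by 5-exo oxa-Michael addition of the 9α-OH to a Δ13-butenolide.
2. The butenolide ring is bought intact; C12–C13 comes from Negishi coupling of a C-12 alkylzinc with 4-bromofuran-2(5H)-one.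
3. The 6-oxo-7β-hydroxy unit comes from a 7-ketone by 1,2-transposition (Δ6 silyl enol ether, hydroboration, oxidation).
4. The 9α-OH and 8α-methyl come from SmI2 opening of an 8α,9α-epoxy-7-ketone, made by allylic oxidation and epoxidation of a Δ8 alkene.
5. Rings A/B with C-5 and C-10 come from (+)-sclareolide. Ring order: decalin (chiral pool), butenolide (bought), spiro-tetrahydrofuran.

## Route

Step 1
Reactants: 1 (+)-sclareolide
Product: 2 methyl 13,14,15,16-tetranorlabd-8-en-12-oate
Conditions: conc. H2SO4, MeOH, reflux, 24 h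
Reagents that add atoms: methanol, CO
Why: Acid-mediated E1 opening of the tertiary lactone C8–O bond with Fischer esterification gives, after equilibration, the tetrasubstituted Zaitsev Δ8(9) alkene as major isomer (minor Δ7/Δ8(17) isomers removed on AgNO3–silica), with C-5 and C-10 untouched.

Step 2
Reactants: 2 methyl 13,14,15,16-tetranorlabd-8-en-12-oate
Product: 3 13,14,15,16-tetranorlabd-8-en-12-ol
Conditions: LiAlH4, THF, 0 °C to rt
Reagents that add atoms: none
Why: Hydride reduction of the ester to the primary alcohol; the tetrasubstituted alkene is inert.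

Step 3
Reactants: 3 13,14,15,16-tetranorlabd-8-en-12-ol
Product: 4 12-bromo-13,14,15,16-tetranorlabd-8-ene
Conditions: CBr4, PPh3, CH2Cl2, 0 °C
Reagents that add atoms: carbon tetrabromide, BrC(Br)(Br)Br
Why: Appel bromination of the unhindered primary alcohol gives a C-12 handle that tolerates the oxidations, SmI2, LDA and borane used later.

Step 4
Reactants: 4 12-bromo-13,14,15,16-tetranorlabd-8-ene
Product: 5 12-bromo-13,14,15,16-tetranorlabd-8-en-7-one
Conditions: CrO3, 3,5-dimethylpyrazole, CH2Cl2, −20 °C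
Reagents that add atoms: chromium trioxide, O=[Cr](=O)=O
Why: Salmond allylic oxidation takes the ring C-7 methylene to the conjugated cyclohexenone, because C-11 is shielded by C-20/C-1 and deactivated by the β-bromine.

Step 5
Reactants: 5 12-bromo-13,14,15,16-tetranorlabd-8-en-7-one
Product: 6 12-bromo-8α,9α-epoxy-13,14,15,16-tetranorlabdan-7-one
Conditions: DMDO (acetone solution), CH2Cl2, 0 °C to rt
Reagents that add atoms: dimethyldioxirane, CC1(C)OO1
Why: Neutral electrophilic epoxidation of the dialkyl-substituted enone alkene occurs anti to the axial C-10 β-methyl, setting C-8 and C-9 as the α-epoxide and avoiding base-induced loss of HBr through the dienolate.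

Step 6
Reactants: 6 12-bromo-8α,9α-epoxy-13,14,15,16-tetranorlabdan-7-one
Product: 7 12-bromo-9α-hydroxy-13,14,15,16-tetranorlabdan-7-one (8α-methyl, 8β-H)
Conditions: SmI2 (2.2 equiv), THF/MeOH, −78 °C
Reagents that add atoms: none
Why: SmI2 reduction of the α,β-epoxy ketone cleaves the Cα–O bond (C-8) and keeps the 9α-oxygen; axial β-face protonation of the samarium enolate gives the equatorial 8α-methyl, also the thermodynamic epimer since 8β-methyl would be 1,3-diaxial to C-20.

Step 7
Reactants: 7 12-bromo-9α-hydroxy-13,14,15,16-tetranorlabdan-7-one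
Product: 9 12-bromo-7,9α-bis(triethylsilyloxy)-13,14,15,16-tetranorlabd-6-ene, via dilithium alkoxide enolate 8 (not isolated)
Conditions: LDA (2.4 equiv), THF, −78 °C; then TESOTf (3.5 equiv), −78 to −40 °C
Reagents that add atoms: triethylsilyl trifluoromethanesulfonate, CC[Si](CC)(CC)OS(=O)(=O)C(F)(F)F; lithium diisopropylamide, [Li]N(C(C)C)C(C)C (lithium of 8 only)
Why: Kinetic deprotonation of the OH and then of the less substituted C-6 gives a dianion that cannot eliminate (oxide leaving group), and O-silylation of both oxygens gives the Δ6 silyl enol ether and the 9-O-TES ether without touching C-8.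

Step 8
Reactants: 9 12-bromo-7,9α-bis(triethylsilyloxy)-13,14,15,16-tetranorlabd-6-ene
Product: 11 12-bromo-7β,9α-bis(triethylsilyloxy)-13,14,15,16-tetranorlabdan-6α-ol, via 6α-boryl adduct 10 (not isolated)
Conditions: BH3·THF, THF, 0 °C to rt; then 3 M NaOH, 30% H2O2, 0 °C
Reagents that add atoms: hydrogen peroxide, OO; borane–THF, B.C1CCOC1 (boron of 10 only)
Why: Hydroboration–oxidation of the silyl enol ether puts boron on C-6 (β to oxygen) by syn addition from the α face, the β face being blocked by the axial C-4 and C-10 methyls, so hydrogen enters C-7 from below and the 7-oxygen becomes β (7R).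

Step 9
Reactants: 11 12-bromo-7β,9α-bis(triethylsilyloxy)-13,14,15,16-tetranorlabdan-6α-ol
Product: 12 12-bromo-7β,9α-bis(triethylsilyloxy)-13,14,15,16-tetranorlabdan-6-one
Conditions: Dess–Martin periodinane, CH2Cl2, rt
Reagents that add atoms: none
Why: Dess–Martin oxidation of the hindered secondary alcohol completes the 1,2-carbonyl transposition under non-epimerising conditions, leaving the equatorial 7β-OTES and the trans ring fusion intact.

Step 10
Reactants: 12 12-bromo-7β,9α-bis(triethylsilyloxy)-13,14,15,16-tetranorlabdan-6-one; 13 4-bromofuran-2(5H)-one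
Product: 15 7β,9α-bis(triethylsilyloxy)-6-oxolabd-13-en-15,16-olide, via alkylzinc bromide 14 (not isolated)
Conditions: Zn dust, LiCl, THF, 50 °C; then 13, Pd(OAc)2 (cat.), SPhos (cat.), THF, rt
Reagents that add atoms: zinc, [Zn] (zinc of 14 only)
Why: Knochel zinc insertion into the primary bromide and sp3–sp2 Negishi coupling with the vinylogous acyl bromide form C12–C13; the ketone and silyl ethers tolerate the alkylzinc.

Step 11
Reactants: 15 7β,9α-bis(triethylsilyloxy)-6-oxolabd-13-en-15,16-olide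
Product: 17 (13R)-9α,13-epoxy-7β-hydroxy-6-oxolabdan-15,16-olide (target), via seco diol 16 (not isolated)
Conditions: TBAF (1 M in THF), THF, 0 °C to rt
Reagents that add atoms: none
Why: Fluoride removes both TES groups and the basic medium drives a reversible 5-exo-trig intramolecular oxa-Michael addition of the 9α-alkoxide to C-13 of the butenolide; C-13 is set with little substrate bias, so roughly equal 13R and 13S epimers are expected, the 13R target is separated and the 13S epimer is recycled through the same equilibrium.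

## Compound list

1 | (+)-sclareolide, (3aR,5aS,9aS,9bR)-3a,6,6,9a-tetramethyldecahydronaphtho[2,1-b]furan-2(1H)-one | C[C@@]12CC[C@H]3C(C)(C)CCC[C@]3(C)[C@H]1CC(=O)O2 | starting material
2 | methyl 13,14,15,16-tetranorlabd-8-en-12-oate (5S,10S) | CC1=C(CC(=O)OC)[C@@]2(C)CCCC(C)(C)[C@@H]2CC1 | intermediate
3 | 13,14,15,16-tetranorlabd-8-en-12-ol (5S,10S) | CC1=C(CCO)[C@@]2(C)CCCC(C)(C)[C@@H]2CC1 | intermediate
4 | 12-bromo-13,14,15,16-tetranorlabd-8-ene (5S,10S) | CC1=C(CCBr)[C@@]2(C)CCCC(C)(C)[C@@H]2CC1 | intermediate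
5 | 12-bromo-13,14,15,16-tetranorlabd-8-en-7-one | CC1=C(CCBr)[C@@]2(C)CCCC(C)(C)[C@@H]2CC1=O | intermediate
6 | 12-bromo-8α,9α-epoxy-13,14,15,16-tetranorlabdan-7-one | C[C@@]12C(=O)C[C@H]3C(C)(C)CCC[C@]3(C)[C@]1(CCBr)O2 | intermediate
7 | 12-bromo-9α-hydroxy-13,14,15,16-tetranorlabdan-7-one (8α-methyl, 8β-H) | C[C@@H]1C(=O)C[C@H]2C(C)(C)CCC[C@]2(C)[C@@]1(O)CCBr | intermediate
8 | dilithium 9α-alkoxide Δ6-enolate of 7 | C[C@@H]1C(O[Li])=C[C@H]2C(C)(C)CCC[C@]2(C)[C@@]1(O[Li])CCBr | intermediate (not isolated)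
9 | 12-bromo-7,9α-bis(triethylsilyloxy)-13,14,15,16-tetranorlabd-6-ene (8α-methyl) | C[C@@H]1C(O[Si](CC)(CC)CC)=C[C@H]2C(C)(C)CCC[C@]2(C)[C@@]1(O[Si](CC)(CC)CC)CCBr | intermediate
10 | 6α-boranyl-12-bromo-7β,9α-bis(triethylsilyloxy)-13,14,15,16-tetranorlabdane | C[C@@H]1[C@@H](O[Si](CC)(CC)CC)[C@H](B)[C@H]2C(C)(C)CCC[C@]2(C)[C@@]1(O[Si](CC)(CC)CC)CCBr | intermediate (not isolated)
11 | 12-bromo-7β,9α-bis(triethylsilyloxy)-13,14,15,16-tetranorlabdan-6α-ol | C[C@@H]1[C@@H](O[Si](CC)(CC)CC)[C@H](O)[C@H]2C(C)(C)CCC[C@]2(C)[C@@]1(O[Si](CC)(CC)CC)CCBr | intermediate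
12 | 12-bromo-7β,9α-bis(triethylsilyloxy)-13,14,15,16-tetranorlabdan-6-one | C[C@@H]1[C@@H](O[Si](CC)(CC)CC)C(=O)[C@H]2C(C)(C)CCC[C@]2(C)[C@@]1(O[Si](CC)(CC)CC)CCBr | intermediate
13 | 4-bromofuran-2(5H)-one | O=C1OCC(Br)=C1 | starting material
14 | [6-oxo-7β,9α-bis(triethylsilyloxy)-13,14,15,16-tetranorlabdan-12-yl]zinc bromide | C[C@@H]1[C@@H](O[Si](CC)(CC)CC)C(=O)[C@H]2C(C)(C)CCC[C@]2(C)[C@@]1(O[Si](CC)(CC)CC)CC[Zn]Br | intermediate (not isolated)
15 | 7β,9α-bis(triethylsilyloxy)-6-oxolabd-13-en-15,16-olide (4-alkylfuran-2(5H)-one) | C[C@@H]1[C@@H](O[Si](CC)(CC)CC)C(=O)[C@H]2C(C)(C)CCC[C@]2(C)[C@@]1(O[Si](CC)(CC)CC)CCC1=CC(=O)OC1 | intermediate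
16 | 7β,9α-dihydroxy-6-oxolabd-13-en-15,16-olide | C[C@@H]1[C@@H](O)C(=O)[C@H]2C(C)(C)CCC[C@]2(C)[C@@]1(O)CCC1=CC(=O)OC1 | intermediate (not isolated)
17 | (5S,7R,8R,9R,10S,13R)-9α,13-epoxy-7β-hydroxy-6-oxolabdan-15,16-olide | C[C@@H]1[C@@H](O)C(=O)[C@H]2C(C)(C)CCC[C@]2(C)[C@@]12CC[C@@]1(COC(=O)C1)O2 | target

## Step count and risks

Total step count: 11. Longest linear sequence: 11 steps (1 to 17; 13 is bought).

The three steps most likely to fail:

**Step 4 (site of allylic oxidation, C-7 against C-11, and over-oxidation).** The fallback sets out from 2 and comes back at 5. The ester 2 is oxidised instead of the bromide (CrO3/3,5-dimethylpyrazole), where C-11 is α to the ester carbonyl and no longer competes, giving methyl 7-oxo-13,14,15,16-tetranorlabd-8-en-12-oate F1. LiAlH4 reduces ester and ketone together to 13,14,15,16-tetranorlabd-8-ene-7β,12-diol F2 (major epimer; the 7α-epimer converges). MnO2 re-oxidises only the allylic alcohol to 12-hydroxy-13,14,15,16-tetranorlabd-8-en-7-one F3, and Appel bromination (CBr4, PPh3) gives 5.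

**Step 7 (regioselective enolisation of a β-hydroxy ketone; retro-aldol or C-8 enolisation).** The fallback sets out from 6 and comes back at 12. The epoxy ketone 6, which has C-6 as its only enolisable position and no free hydroxyl, is converted with LDA/TESCl into 12-bromo-8α,9α-epoxy-7-(triethylsilyloxy)-13,14,15,16-tetranorlabd-6-ene F4. Rubottom oxidation with DMDO from the α face and mild acid work-up gives 12-bromo-8α,9α-epoxy-6α-hydroxy-13,14,15,16-tetranorlabdan-7-one F5. SmI2 at −90 °C opens the epoxide faster than it removes the α-hydroxyl, giving 12-bromo-6α,9α-dihydroxy-13,14,15,16-tetranorlabdan-7-one F6. A base-catalysed α-ketol transposition through the enediol (cat. DBU, toluene, 60 °C) moves the carbonyl to C-6, which relieves the peri interaction of the 6α-oxygen with the equatorial C-4 methyl and leaves the equatorial 7β-alcohol, 12-bromo-7β,9α-dihydroxy-13,14,15,16-tetranorlabdan-6-one F7. Double silylation (TESOTf, 2,6-lutidine) gives 12.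

**Step 11 (no substrate control at C-13; base-sensitive α-ketol).** The fallback sets out from 15 and comes back at 17. Both TES groups are removed under acidic conditions (HF·pyridine, THF, 0 °C), where no cyclisation occurs, and the seco diol 16 is isolated. The ring is then closed in a separate, kinetically controlled step with a chiral bifunctional Brønsted base (iminophosphorane–thiourea type), choosing the catalyst enantiomer that delivers O-9 to the C-13 face giving 13R, so that reagent control replaces the thermodynamic cascade. No new compound is made (F0).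

## Further compounds

F1 | step 4 | methyl 7-oxo-13,14,15,16-tetranorlabd-8-en-12-oate | CC1=C(CC(=O)OC)[C@@]2(C)CCCC(C)(C)[C@@H]2CC1=O
F2 | step 4 | 13,14,15,16-tetranorlabd-8-ene-7β,12-diol | CC1=C(CCO)[C@@]2(C)CCCC(C)(C)[C@@H]2C[C@@H]1O
F3 | step 4 | 12-hydroxy-13,14,15,16-tetranorlabd-8-en-7-one | CC1=C(CCO)[C@@]2(C)CCCC(C)(C)[C@@H]2CC1=O
F4 | step 7 | 12-bromo-8α,9α-epoxy-7-(triethylsilyloxy)-13,14,15,16-tetranorlabd-6-ene | C[C@@]12C(O[Si](CC)(CC)CC)=C[C@H]3C(C)(C)CCC[C@]3(C)[C@]1(CCBr)O2
F5 | step 7 | 12-bromo-8α,9α-epoxy-6α-hydroxy-13,14,15,16-tetranorlabdan-7-one | C[C@@]12C(=O)[C@H](O)[C@H]3C(C)(C)CCC[C@]3(C)[C@]1(CCBr)O2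
F6 | step 7 | 12-bromo-6α,9α-dihydroxy-13,14,15,16-tetranorlabdan-7-one | C[C@@H]1C(=O)[C@H](O)[C@H]2C(C)(C)CCC[C@]2(C)[C@@]1(O)CCBr
F7 | step 7 | 12-bromo-7β,9α-dihydroxy-13,14,15,16-tetranorlabdan-6-one | C[C@@H]1[C@@H](O)C(=O)[C@H]2C(C)(C)CCC[C@]2(C)[C@@]1(O)CCBr
F0 | step 11 | none | none
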